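**Assumption:** natural trans-phytol (2E,7R,11R; from chlorophyll) is bought as the single isomer; a batch that contains Z isomer is chromatographed before use.

## Retrosynthetic overview

1. Both stereocentres (7′R, 11′R) and the 2′E alkene are bought in natural phytol 1; the route creates no stereocentre and only has to leave these untouched.
2. Phytol 1 is activated at C1′ (alkoxysulfonium salt 2, then allylic chloride 3) and converted into the nucleophilic allylstannane 4.
3. Key disconnection: the C3–C1′ bond between quinone and side chain. It is made by BF3-promoted conjugate (Michael-type) allylation of menadione 5 with 4; the resulting hydroquinone 6 is oxidised to phylloquinone 7.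
4. Rings: none is formed; the naphthoquinone bicycle comes intact from 5.

## Route

**Step 1**
Reactants: 1 natural phytol [(2E,7R,11R)-3,7,11,15-tetramethylhexadec-2-en-1-ol]
Product: 3 phytyl chloride [(2E,7R,11R)-1-chloro-3,7,11,15-tetramethylhexadec-2-ene], via alkoxysulfonium salt 2 (not isolated)
Conditions: NCS (1.2 equiv), Me2S (1.3 equiv), CH2Cl2, −40 °C; add 1, −40 → 0 °C, 2 h; pentane/brine work-up, used without storage
Reagents that add atoms: N-chlorosuccinimide, O=C1CCC(=O)N1Cl; dimethyl sulfide, CSC (its atoms are held only in intermediate 2)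
Why: Corey–Kim allylic chlorination: chloride displaces the alkoxysulfonium group by SN2 at the primary carbon under non-acidic conditions, so there is no allylic transposition and no E/Z loss, and the remote stereocentres are untouched.

**Step 2**
Reactants: 3 phytyl chloride
Product: 4 phytyltrimethylstannane [trimethyl[(2E,7R,11R)-3,7,11,15-tetramethylhexadec-2-en-1-yl]stannane]
Conditions: Me3SnCl, Li, THF, 0 °C → rt (gives Me3SnLi); then 3, −78 → 0 °C, 2 h; aqueous work-up; chromatography on Et3N-deactivated silica
Reagents that add atoms: trimethyltin chloride, C[Sn](C)(C)Cl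
Why: Stannyl-anion alkylation: the soft Me3Sn anion displaces the primary allylic chloride by direct SN2 at C1′ without transposition, so the E alkene is kept and no stereocentre is involved.

**Step 3**
Reactants: 4 phytyltrimethylstannane; 5 menadione (2-methyl-1,4-naphthoquinone)
Product: 7 phylloquinone [2-methyl-3-[(2E,7R,11R)-3,7,11,15-tetramethylhexadec-2-en-1-yl]naphthalene-1,4-dione], via phyllohydroquinone 6 (not isolated)
Conditions: 5 (1.3 equiv), BF3·OEt2 (2.5 equiv), CH2Cl2, −78 °C; add 4 dropwise, −78 → −20 °C, dark; brine quench; crude product, Ag2O, Et2O, rt, 1 h; chromatography (hexane/Et2O), E/Z checked by 1H NMR and HPLC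
Reagents that add atoms: none
Why: Lewis-acid-mediated allylstannane–quinone coupling (a Sakurai-type Michael allylation): the BF3-activated enedione takes the allyl group from tin at its only unsubstituted carbon C3, bonding through the unhindered C1′ so that the 2′E alkene and the 7′R,11′R centres are carried over unchanged; tautomerisation gives hydroquinone 6, Ag2O restores the quinone, and no new stereocentre is formed.

## Compound list

1 | natural phytol, (2E,7R,11R)-3,7,11,15-tetramethylhexadec-2-en-1-ol | OC/C=C(\C)CCC[C@H](C)CCC[C@H](C)CCCC(C)C | starting material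
2 | dimethyl(phytyloxy)sulfonium chloride (alkoxysulfonium salt, 2E,7R,11R) | C[S+](C)OC/C=C(\C)CCC[C@H](C)CCC[C@H](C)CCCC(C)C.[Cl-] | intermediate (not isolated)
3 | phytyl chloride, (2E,7R,11R)-1-chloro-3,7,11,15-tetramethylhexadec-2-ene | ClC/C=C(\C)CCC[C@H](C)CCC[C@H](C)CCCC(C)C | intermediate
4 | phytyltrimethylstannane, trimethyl[(2E,7R,11R)-3,7,11,15-tetramethylhexadec-2-en-1-yl]stannane | C[Sn](C)(C)C/C=C(\C)CCC[C@H](C)CCC[C@H](C)CCCC(C)C | intermediate
5 | menadione, 2-methyl-1,4-naphthoquinone | CC1=CC(=O)c2ccccc2C1=O | starting material
6 | phyllohydroquinone, 2-methyl-3-[(2E,7R,11R)-phytyl]naphthalene-1,4-diol | Cc1c(C/C=C(\C)CCC[C@H](C)CCC[C@H](C)CCCC(C)C)c(O)c2ccccc2c1O | intermediate (not isolated)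
7 | phylloquinone (vitamin K1), 2-methyl-3-[(2E,7R,11R)-3,7,11,15-tetramethylhexadec-2-en-1-yl]naphthalene-1,4-dione | CC1=C(C/C=C(\C)CCC[C@H](C)CCC[C@H](C)CCCC(C)C)C(=O)c2ccccc2C1=O | target

## Totals

Total step count: 3.
Longest linear sequence: 3 steps (1 → 3 → 4 → 7); menadione 5 enters in the last step.

## Steps most likely to fail, with fallbacks

**Step 3 (highest risk).** The yield is expected to be only moderate. Hydroquinone 6 can exchange redox state with unreacted 5, BF3 can cyclise 6 to the chromanol if the mixture warms, and some E/Z leakage is possible.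
Fallback: it sets out from 5, uses chloride 3 as the electrophile, and comes back at 7. Menadione 5 is masked by Diels–Alder reaction with freshly cracked cyclopentadiene (EtOH, rt) as the menadione–cyclopentadiene adduct F1 (racemic, endo). KOtBu in THF at 0 °C converts it into the potassium enolate F2, which is C-alkylated by 3 in an SN2 reaction that does not touch the E alkene, giving the C-phytylated adduct F3. Heating F3 in toluene at 110 °C (retro-Diels–Alder) expels cyclopentadiene and delivers 7.

**Step 2.** The stannyl anion can cause electron-transfer homocoupling of 3 or some SN2′ attack, and 4 can protodestannylate on acidic silica.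
Fallback: it sets out from 1 and comes back at 4. Phytol 1 is acetylated (Ac2O, pyridine, DMAP cat., CH2Cl2) to phytyl acetate F4. This is stannylated without any stannyl anion by Me3SnSnMe3 and catalytic Pd(PPh3)4 in THF at 50 °C, through a π-allyl complex of divalent palladium that takes tin at the less hindered C1′ terminus. The E/Z ratio of 4 is checked before use.

**Step 1.** The allylic chloride can ionise to the tertiary chloride, lose some E purity, or decompose on storage.
Fallback: it sets out from 1 and comes back at 4, so no allylic halide is ever isolated. Phytol 1 is deprotonated with n-BuLi in THF at −78 °C to lithium phytoxide F5, and MsCl is added to form phytyl mesylate F6 in the flask. The Me3SnLi solution of step 2 is then added directly at −78 °C, and SN2 displacement of the mesylate gives 4 with the alkene geometry retained.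

## Further compounds

F1 | step 3 | menadione–cyclopentadiene Diels–Alder adduct, 4a-methyl-1,4,4a,9a-tetrahydro-1,4-methanoanthracene-9,10-dione (racemic, endo, cis-fused; ring stereocentres are erased in the retro-Diels–Alder reaction) | CC12C(=O)c3ccccc3C(=O)C1C1C=CC2C1
F2 | step 3 | potassium enolate of the adduct | CC12C(=O)c3ccccc3C([O-])=C1C1C=CC2C1.[K+]
F3 | step 3 | C-phytylated adduct, 4a-methyl-9a-[(2E,7R,11R)-phytyl]-1,4,4a,9a-tetrahydro-1,4-methanoanthracene-9,10-dione (mixture at the ring stereocentres) | CC12C(=O)c3ccccc3C(=O)C1(C/C=C(\C)CCC[C@H](C)CCC[C@H](C)CCCC(C)C)C1C=CC2C1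
F4 | step 2 | phytyl acetate, (2E,7R,11R) | CC(=O)OC/C=C(\C)CCC[C@H](C)CCC[C@H](C)CCCC(C)C
F5 | step 1 | lithium phytoxide, (2E,7R,11R) | [Li+].[O-]C/C=C(\C)CCC[C@H](C)CCC[C@H](C)CCCC(C)C
F6 | step 1 | phytyl mesylate, (2E,7R,11R) | CS(=O)(=O)OC/C=C(\C)CCC[C@H](C)CCC[C@H](C)CCCC(C)C
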